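**Plan**
- Cuts, in retrosynthetic order: the C3–C4 bond of the flavan pyran ring (ring-closing metathesis; the alkene is later hydrogenated together with all benzyl ethers), O1–C2 (iridium-catalysed allylic etherification), C4–C4a (ortho-formylation, then methylenation), and the aryl–aryl bond between C3 of the flavone and C6 of the flavan (Suzuki–Miyaura coupling).
- Enabling feature: C3 and C4 are adjacent CH2 groups, C4 on aromatic C4a ortho to O1 and C3 on the O-bearing benzylic carbon C2, so each can be the terminal carbon of an alkene in a 2-vinylaryl 1-arylallyl ether.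
- Regiochemistry: with the flavone para to the future O1, ring A of the flavan is symmetric about its C6···C8a axis until C4 is attached, so C4a and C8 are equivalent and the 6- versus 8-linkage question does not arise.
- Forward: apigenin → tribenzyl ether → 3-iodide; 3,5-bis(benzyloxy)phenol → para-bromide → silyl ether → boronic acid; coupling; desilylation; formylation; Wittig; etherification; metathesis closes ring C of the flavan; one hydrogenation gives the hexaphenol.
- Stereochemistry: C2 (S) is set by the chiral phosphoramidite ligand in the etherification (step 13) and is carried unchanged through ring closure and hydrogenation.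

Key step: step 14

Remark: the aryl–aryl axis between C3 of the flavone and C6 of the flavan carries no descriptor in the target and is taken as not configurationally fixed (16–20 may show rotamers); 3,5-bis(benzyloxy)phenol is taken as purchasable.

**Route**

Step 1
Reactants: 1 apigenin
Product: 2 5,7-bis(benzyloxy)-2-[4-(benzyloxy)phenyl]-4H-chromen-4-one
Conditions: BnBr (4.5 equiv), K2CO3 (6 equiv), DMF, 80 °C
Reagents that add atoms: benzyl bromide, BrCc1ccccc1
Why: Williamson ether synthesis; excess halide and heat should also alkylate the hydrogen-bonded 5-OH.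

Step 2
Reactants: 2 5,7-bis(benzyloxy)-2-[4-(benzyloxy)phenyl]-4H-chromen-4-one
Product: 4 5,7-bis(benzyloxy)-2-[4-(benzyloxy)phenyl]-3-iodo-4H-chromen-4-one, via C3-lithiated flavone 3 (not isolated)
Conditions: LiN(i-Pr)2 (1.2 equiv), THF, −78 °C; I2, −78 °C → 0 °C
Reagents that add atoms: iodine, II
Why: Carbonyl-directed deprotonation of the only vinylic C–H (C3) and iodinolysis of the vinyllithium, a lithiation–halogenation sequence known for 5,7-dialkoxyflavones.

Step 3
Reactants: 5 3,5-bis(benzyloxy)phenol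
Product: 6 3,5-bis(benzyloxy)-4-bromophenol
Conditions: NBS (1.0 equiv), MeCN, −20 °C → 0 °C
Reagents that add atoms: N-bromosuccinimide, O=C1CCC(=O)N1Br
Why: Electrophilic aromatic bromination, expected mainly para to the free hydroxyl in a polar solvent; the symmetric para isomer should be easy to tell from, and separate from, any ortho isomer.

Step 4
Reactants: 6 3,5-bis(benzyloxy)-4-bromophenol
Product: 7 [3,5-bis(benzyloxy)-4-bromophenoxy]triisopropylsilane
Conditions: i-Pr3SiCl, imidazole, DMF, rt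
Reagents that add atoms: triisopropylsilyl chloride, CC(C)[Si](Cl)(C(C)C)C(C)C
Why: Phenol silylation; the bulky silyl ether should survive n-BuLi and the basic coupling and marks the oxygen that becomes O1.

Step 5
Reactants: 7 [3,5-bis(benzyloxy)-4-bromophenoxy]triisopropylsilane
Product: 9 [2,6-bis(benzyloxy)-4-(triisopropylsilyloxy)phenyl]boronic acid, via aryllithium 8 (not isolated)
Conditions: n-BuLi, THF, −78 °C; B(OMe)3, −78 °C → rt; 1 M HCl, 0 °C
Reagents that add atoms: trimethyl borate, COB(OC)OC; water, O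
Why: Bromine–lithium exchange at −78 °C should outrun benzylic deprotonation, and borylation followed by hydrolysis gives the boronic acid.

Step 6
Reactants: 10 4-(benzyloxy)benzaldehyde
Product: 11 ethyl (E)-3-[4-(benzyloxy)phenyl]prop-2-enoate
Conditions: (EtO)2P(O)CH2CO2Et, NaH, THF, 0 °C → rt
Reagents that add atoms: triethyl phosphonoacetate, CCOC(=O)CP(=O)(OCC)OCC
Why: Horner–Wadsworth–Emmons olefination, reliably E-selective with aryl aldehydes.

Step 7
Reactants: 11 ethyl (E)-3-[4-(benzyloxy)phenyl]prop-2-enoate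
Product: 12 (E)-3-[4-(benzyloxy)phenyl]prop-2-en-1-ol
Conditions: i-Bu2AlH (2.2 equiv), CH2Cl2, −78 °C; aq. KNaC4H4O6
Reagents that add atoms: none
Why: 1,2-Reduction of the conjugated ester to the allylic alcohol with the alkene geometry retained.

Step 8
Reactants: 12 (E)-3-[4-(benzyloxy)phenyl]prop-2-en-1-ol
Product: 13 (E)-3-[4-(benzyloxy)phenyl]prop-2-en-1-yl methyl carbonate
Conditions: ClCO2Me, pyridine, CH2Cl2, 0 °C
Reagents that add atoms: methyl chloroformate, COC(=O)Cl
Why: O-Acylation to the linear allylic carbonate, the standard electrophile for iridium-catalysed allylic substitution.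

Step 9
Reactants: 4 5,7-bis(benzyloxy)-2-[4-(benzyloxy)phenyl]-3-iodo-4H-chromen-4-one; 9 [2,6-bis(benzyloxy)-4-(triisopropylsilyloxy)phenyl]boronic acid
Product: 14 5,7-bis(benzyloxy)-2-[4-(benzyloxy)phenyl]-3-[2,6-bis(benzyloxy)-4-(triisopropylsilyloxy)phenyl]-4H-chromen-4-one
Conditions: Pd(OAc)2 (5 mol %), SPhos (2-dicyclohexylphosphino-2',6'-dimethoxybiphenyl, 10 mol %), K3PO4 (3 equiv), 9 (2 equiv), toluene/H2O 10:1, 90 °C
Reagents that add atoms: none
Why: Suzuki–Miyaura coupling; the activated 3-iodochromone adds readily to palladium and the bulky electron-rich biarylphosphine is suited to 2,6-dialkoxyarylboronic acids and hindered halides.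

Step 10
Reactants: 14 5,7-bis(benzyloxy)-2-[4-(benzyloxy)phenyl]-3-[2,6-bis(benzyloxy)-4-(triisopropylsilyloxy)phenyl]-4H-chromen-4-one
Product: 15 5,7-bis(benzyloxy)-2-[4-(benzyloxy)phenyl]-3-[2,6-bis(benzyloxy)-4-hydroxyphenyl]-4H-chromen-4-one
Conditions: Bu4NF (1.2 equiv), AcOH (1.2 equiv), THF, 0 °C
Reagents that add atoms: none
Why: Fluoride-mediated cleavage of the aryl silyl ether, buffered so that no free phenoxide is exposed.

Step 11
Reactants: 15 5,7-bis(benzyloxy)-2-[4-(benzyloxy)phenyl]-3-[2,6-bis(benzyloxy)-4-hydroxyphenyl]-4H-chromen-4-one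
Product: 16 2,4-bis(benzyloxy)-3-{5,7-bis(benzyloxy)-2-[4-(benzyloxy)phenyl]-4-oxo-4H-chromen-3-yl}-6-hydroxybenzaldehyde
Conditions: MgCl2 (2 equiv), Et3N (4 equiv), (CH2O)n (6 equiv), MeCN, 80 °C; 1 M HCl
Reagents that add atoms: paraformaldehyde (as formaldehyde), C=O
Why: Magnesium phenoxide-directed ortho-formylation (hydroxymethylation, then hydride transfer to a second formaldehyde); the two ortho positions are equivalent, so only one regioisomer can form and the flavan is fixed as 6-linked.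

Step 12
Reactants: 16 2,4-bis(benzyloxy)-3-{5,7-bis(benzyloxy)-2-[4-(benzyloxy)phenyl]-4-oxo-4H-chromen-3-yl}-6-hydroxybenzaldehyde
Product: 17 3-[2,6-bis(benzyloxy)-4-hydroxy-3-vinylphenyl]-5,7-bis(benzyloxy)-2-[4-(benzyloxy)phenyl]-4H-chromen-4-one
Conditions: Ph3PCH3Br (3.5 equiv), KOt-Bu (3.3 equiv), THF, 0 °C → rt
Reagents that add atoms: methyltriphenylphosphonium bromide, C[P+](c1ccccc1)(c1ccccc1)c1ccccc1.[Br-]
Why: Wittig methylenation of a salicylaldehyde with excess ylide (the first equivalent is consumed by the phenol); the hindered vinylogous-ester carbonyl of the flavone should not react.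

Step 13
Reactants: 17 3-[2,6-bis(benzyloxy)-4-hydroxy-3-vinylphenyl]-5,7-bis(benzyloxy)-2-[4-(benzyloxy)phenyl]-4H-chromen-4-one; 13 (E)-3-[4-(benzyloxy)phenyl]prop-2-en-1-yl methyl carbonate
Product: 19 3-[2,6-bis(benzyloxy)-4-{[(1S)-1-(4-(benzyloxy)phenyl)prop-2-en-1-yl]oxy}-3-vinylphenyl]-5,7-bis(benzyloxy)-2-[4-(benzyloxy)phenyl]-4H-chromen-4-one, via lithium phenoxide 18 (not isolated)
Conditions: LiN(SiMe3)2 (1.0 equiv), THF, 0 °C; then 13 (1.5 equiv), [Ir(cod)Cl]2 (2.5 mol %), (Sa,S,S)-O,O'-(1,1'-binaphthyl-2,2'-diyl) N,N-bis(1-phenylethyl)phosphoramidite (5 mol %, pre-activated with n-PrNH2), THF, rt → 40 °C; H2O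
Reagents that add atoms: none
Why: Iridium-catalysed asymmetric allylic etherification: the carbonate ionizes to a π-allyl iridium complex and the phenoxide attacks its aryl-substituted terminus on the face fixed by the phosphoramidite ligand, giving the branched ether and the only stereocenter (S expected with the ligand enantiomer named, its mirror image being used should the sense prove opposite).

Step 14
Reactants: 19 3-[2,6-bis(benzyloxy)-4-{[(1S)-1-(4-(benzyloxy)phenyl)prop-2-en-1-yl]oxy}-3-vinylphenyl]-5,7-bis(benzyloxy)-2-[4-(benzyloxy)phenyl]-4H-chromen-4-one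
Product: 20 (2S)-5,7-bis(benzyloxy)-2-[4-(benzyloxy)phenyl]-6-{5,7-bis(benzyloxy)-2-[4-(benzyloxy)phenyl]-4-oxo-4H-chromen-3-yl}-2H-chromene
Conditions: second-generation Grubbs catalyst RuCl2(=CHPh)(PCy3)(H2IMes) (5–10 mol %), 1,4-benzoquinone (10 mol %), CH2Cl2 (0.005 M), 40 °C
Reagents that add atoms: none
Why: Ring-closing alkene metathesis by the metal carbene/metallacyclobutane mechanism: the ruthenium benzylidene should first engage the monosubstituted allyl-ether alkene, and the new alkylidene then adds to the neighbouring 2,6-dioxygenated styrene through a ruthenacyclobutane that collapses with loss of ethene to the C3=C4 bond. The closest known reaction type is the ring-closing metathesis of 2-vinylaryl allyl ethers to 2H-chromenes. The pyran ring is closed as a six-membered ring by joining the two terminal sp2 carbons C3 and C4, the new double bond being endocyclic and necessarily cis. No stereocenter is formed; C2, set in step 13, is a spectator because neither its C–H nor its C–O bond enters the metallacycle. The step needs cyclization to win over cross-metathesis and over ruthenium hydride-induced migration of the allyl double bond, which high dilution, the ortho placement of the two alkenes and added benzoquinone should secure, while the tetrasubstituted, electron-poor C2=C3 bond of the flavone cannot compete.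

Step 15
Reactants: 20 (2S)-5,7-bis(benzyloxy)-2-[4-(benzyloxy)phenyl]-6-{5,7-bis(benzyloxy)-2-[4-(benzyloxy)phenyl]-4-oxo-4H-chromen-3-yl}-2H-chromene
Product: 21 3-[(2S)-5,7-dihydroxy-2-(4-hydroxyphenyl)chroman-6-yl]-5,7-dihydroxy-2-(4-hydroxyphenyl)-4H-chromen-4-one (CNP0304187.1)
Conditions: H2 (1 atm), Pd/C (10 wt % Pd), EtOAc/MeOH 1:1, rt
Reagents that add atoms: none
Why: Heterogeneous hydrogenation should saturate the cis-disubstituted C3=C4 bond and cleave all six benzyl ethers in one operation, leaving the tetrasubstituted C2=C3 bond of the flavone and the configuration at C2 untouched.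

**Compound list**
1 | apigenin | O=c1cc(-c2ccc(O)cc2)oc2cc(O)cc(O)c12 | starting material
2 | 5,7-bis(benzyloxy)-2-[4-(benzyloxy)phenyl]-4H-chromen-4-one | O=c1cc(-c2ccc(OCc3ccccc3)cc2)oc2cc(OCc3ccccc3)cc(OCc3ccccc3)c12 | intermediate
3 | C3-lithiated flavone (3-lithio derivative of 2) | [Li]c1c(-c2ccc(OCc3ccccc3)cc2)oc2cc(OCc3ccccc3)cc(OCc3ccccc3)c2c1=O | intermediate
4 | 5,7-bis(benzyloxy)-2-[4-(benzyloxy)phenyl]-3-iodo-4H-chromen-4-one | O=c1c(I)c(-c2ccc(OCc3ccccc3)cc2)oc2cc(OCc3ccccc3)cc(OCc3ccccc3)c12 | intermediate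
5 | 3,5-bis(benzyloxy)phenol | Oc1cc(OCc2ccccc2)cc(OCc2ccccc2)c1 | starting material
6 | 3,5-bis(benzyloxy)-4-bromophenol | Oc1cc(OCc2ccccc2)c(Br)c(OCc2ccccc2)c1 | intermediate
7 | [3,5-bis(benzyloxy)-4-bromophenoxy]triisopropylsilane | CC(C)[Si](Oc1cc(OCc2ccccc2)c(Br)c(OCc2ccccc2)c1)(C(C)C)C(C)C | intermediate
8 | [2,6-bis(benzyloxy)-4-(triisopropylsilyloxy)phenyl]lithium | [Li]c1c(OCc2ccccc2)cc(O[Si](C(C)C)(C(C)C)C(C)C)cc1OCc1ccccc1 | intermediate
9 | [2,6-bis(benzyloxy)-4-(triisopropylsilyloxy)phenyl]boronic acid | OB(O)c1c(OCc2ccccc2)cc(O[Si](C(C)C)(C(C)C)C(C)C)cc1OCc1ccccc1 | intermediate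
10 | 4-(benzyloxy)benzaldehyde | O=Cc1ccc(OCc2ccccc2)cc1 | starting material
11 | ethyl (E)-3-[4-(benzyloxy)phenyl]prop-2-enoate | CCOC(=O)/C=C/c1ccc(OCc2ccccc2)cc1 | intermediate
12 | (E)-3-[4-(benzyloxy)phenyl]prop-2-en-1-ol | OC/C=C/c1ccc(OCc2ccccc2)cc1 | intermediate
13 | (E)-3-[4-(benzyloxy)phenyl]prop-2-en-1-yl methyl carbonate | COC(=O)OC/C=C/c1ccc(OCc2ccccc2)cc1 | intermediate
14 | 5,7-bis(benzyloxy)-2-[4-(benzyloxy)phenyl]-3-[2,6-bis(benzyloxy)-4-(triisopropylsilyloxy)phenyl]-4H-chromen-4-one | O=c1c(-c2c(OCc3ccccc3)cc(O[Si](C(C)C)(C(C)C)C(C)C)cc2OCc2ccccc2)c(-c2ccc(OCc3ccccc3)cc2)oc2cc(OCc3ccccc3)cc(OCc3ccccc3)c12 | intermediate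
15 | 5,7-bis(benzyloxy)-2-[4-(benzyloxy)phenyl]-3-[2,6-bis(benzyloxy)-4-hydroxyphenyl]-4H-chromen-4-one | O=c1c(-c2c(OCc3ccccc3)cc(O)cc2OCc2ccccc2)c(-c2ccc(OCc3ccccc3)cc2)oc2cc(OCc3ccccc3)cc(OCc3ccccc3)c12 | intermediate
16 | 2,4-bis(benzyloxy)-3-{5,7-bis(benzyloxy)-2-[4-(benzyloxy)phenyl]-4-oxo-4H-chromen-3-yl}-6-hydroxybenzaldehyde | O=Cc1c(O)cc(OCc2ccccc2)c(-c2c(-c3ccc(OCc4ccccc4)cc3)oc3cc(OCc4ccccc4)cc(OCc4ccccc4)c3c2=O)c1OCc1ccccc1 | intermediate
17 | 3-[2,6-bis(benzyloxy)-4-hydroxy-3-vinylphenyl]-5,7-bis(benzyloxy)-2-[4-(benzyloxy)phenyl]-4H-chromen-4-one | C=Cc1c(O)cc(OCc2ccccc2)c(-c2c(-c3ccc(OCc4ccccc4)cc3)oc3cc(OCc4ccccc4)cc(OCc4ccccc4)c3c2=O)c1OCc1ccccc1 | intermediate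
18 | lithium phenoxide of 17 | [Li]Oc1cc(OCc2ccccc2)c(-c2c(-c3ccc(OCc4ccccc4)cc3)oc3cc(OCc4ccccc4)cc(OCc4ccccc4)c3c2=O)c(OCc2ccccc2)c1C=C | intermediate
19 | 3-[2,6-bis(benzyloxy)-4-{[(1S)-1-(4-(benzyloxy)phenyl)prop-2-en-1-yl]oxy}-3-vinylphenyl]-5,7-bis(benzyloxy)-2-[4-(benzyloxy)phenyl]-4H-chromen-4-one | C=C[C@@H](c1ccc(OCc2ccccc2)cc1)Oc1cc(OCc2ccccc2)c(-c2c(-c3ccc(OCc4ccccc4)cc3)oc3cc(OCc4ccccc4)cc(OCc4ccccc4)c3c2=O)c(OCc2ccccc2)c1C=C | intermediate
20 | (2S)-5,7-bis(benzyloxy)-2-[4-(benzyloxy)phenyl]-6-{5,7-bis(benzyloxy)-2-[4-(benzyloxy)phenyl]-4-oxo-4H-chromen-3-yl}-2H-chromene | O=c1c(-c2c(OCc3ccccc3)cc3c(c2OCc2ccccc2)C=C[C@@H](c2ccc(OCc4ccccc4)cc2)O3)c(-c2ccc(OCc3ccccc3)cc2)oc2cc(OCc3ccccc3)cc(OCc3ccccc3)c12 | intermediate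
21 | 3-[(2S)-5,7-dihydroxy-2-(4-hydroxyphenyl)chroman-6-yl]-5,7-dihydroxy-2-(4-hydroxyphenyl)-4H-chromen-4-one | O=c1c(-c2c(O)cc3c(c2O)CC[C@@H](c2ccc(O)cc2)O3)c(-c2ccc(O)cc2)oc2cc(O)cc(O)c12 | target

**Totals**
Total step count: 15.
Longest linear sequence: 10 steps (5 → 21 through steps 3, 4, 5, 9, 10, 11, 12, 13, 14, 15).

**Steps most likely to fail**

Step 13. Reversible ionization of the electron-rich product ether at iridium may erode the enantiomeric purity and the branched selectivity, or the ortho-substituted phenoxide may attack too slowly. The fallback sets out from 10 and 17 and comes back at 19. Catalytic enantioselective vinylation of aldehyde 10 with Zn(CH=CH2)2 and 3-exo-(dimethylamino)isoborneol (enantiomer chosen for the R product) would give (R)-1-[4-(benzyloxy)phenyl]prop-2-en-1-ol F3. Mitsunobu etherification of 17 with F3 (PPh3, diisopropyl azodicarboxylate, toluene, −20 °C) would then form the O–C2 bond with inversion and deliver 19.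

Step 9. Protodeboronation of the 2,6-dialkoxyarylboronic acid may outrun transmetalation onto the hindered flavonylpalladium iodide, so that coupling stalls. The fallback sets out from 4 and 7 and comes back at 14, with the polarity of the coupling inverted. Iodine–magnesium exchange on 4 with i-PrMgCl·LiCl (THF, −40 °C) should give the flavon-3-ylmagnesium chloride F1. ZnCl2 would convert it into the flavon-3-ylzinc chloride F2. Negishi coupling of F2 with aryl bromide 7 (Pd2(dba)3, XPhos, THF, 60 °C) would give 14 without any boronic acid.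

Step 15. Before the C3=C4 bond is saturated, palladium may cleave the allylic, benzylic C2–O1 bond or shift the double bond toward C2, which would open the pyran ring or scramble the stereocenter. The fallback sets out from 20 and comes back at 21. Diimide, generated from 2-nitrobenzenesulfonyl hydrazide and Et3N (CH2Cl2, rt), would saturate C3=C4 without a metal and give the hexabenzyl (2S)-flavan F4. Hydrogenolysis of F4 (H2, Pd(OH)2/C, THF/MeOH) would then only have to remove the benzyl groups to reach 21.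

**Further compounds**
F1 | step 9 | {5,7-bis(benzyloxy)-2-[4-(benzyloxy)phenyl]-4-oxo-4H-chromen-3-yl}magnesium chloride | Cl[Mg]c1c(-c2ccc(OCc3ccccc3)cc2)oc2cc(OCc3ccccc3)cc(OCc3ccccc3)c2c1=O
F2 | step 9 | {5,7-bis(benzyloxy)-2-[4-(benzyloxy)phenyl]-4-oxo-4H-chromen-3-yl}zinc chloride | Cl[Zn]c1c(-c2ccc(OCc3ccccc3)cc2)oc2cc(OCc3ccccc3)cc(OCc3ccccc3)c2c1=O
F3 | step 13 | (R)-1-[4-(benzyloxy)phenyl]prop-2-en-1-ol | C=C[C@H](c1ccc(OCc2ccccc2)cc1)O
F4 | step 15 | (2S)-5,7-bis(benzyloxy)-2-[4-(benzyloxy)phenyl]-6-{5,7-bis(benzyloxy)-2-[4-(benzyloxy)phenyl]-4-oxo-4H-chromen-3-yl}chromane | O=c1c(-c2c(OCc3ccccc3)cc3c(c2OCc2ccccc2)CC[C@@H](c2ccc(OCc4ccccc4)cc2)O3)c(-c2ccc(OCc3ccccc3)cc2)oc2cc(OCc3ccccc3)cc(OCc3ccccc3)c12
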